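Cuts, last to first: the aldol bond C4–C3′ and the C4′–OH bond; then H–C5/H–C5′ (enone reduction) and H–C1/H–C1′ (allylic transposition from C14–O), back to a C2-symmetric bis-dienone.
Key cut, in each half: C1–C5, C2–C3 and C3–C4. Each hydroazulenone (cyclopentanone C1–C5 fused to the seven-membered ring C1, C5–C10) is read as the alkyne C4≡C5, the allene C10=C1=C2 and carbon monoxide as C3, and the six carbons C5–C4–C15–C15′–C4′–C5′ are those of hexa-1,5-diyne.
Earliest cut: C6–C7 in both halves, by two-directional allylboration–lactonisation of octa-2,6-diynedial with a 2-(borylmethyl)acrylate that carries the silyloxymethyl allene.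
Forward order: the chain is joined and both lactones form first, then both cyclopentenones and both seven-membered rings close in one step, and the linking cyclopentane closes last by aldol addition.
Stereochemistry: C6/C7 come from a catalyst-controlled chair allylboration; C1, C5, C1′, C5′ from α-face hydride delivery; C4′ from α-face enol ether oxidation; C4 and C3′ from the tether-constrained aldol.

Key step: step 8

Remarks before the steps:
- Numbering is that of guaianolides; the unprimed half becomes the ketone half, the primed half the diol half. α is the face of H-1, H-5, H-7 and of the lactone oxygen on C6.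
- Assumption: the (S)-configured phosphoric acid is taken to send the allyl unit to the Si face of the ynal (the mirror image of the sense the (R)-acid shows with simple aldehydes and pinacol allylboronate); if the ester-bearing boronate reverses this, the (R)-acid is used.

Step 1
Reactants: 1 4-chlorobut-2-yn-1-ol
Product: 2 tert-butyl[(4-chlorobut-2-yn-1-yl)oxy]dimethylsilane
Conditions: TBSCl, imidazole, CH2Cl2, 0 °C to rt
Reagents that add atoms: tert-butyldimethylsilyl chloride, `CC(C)(C)[Si](C)(C)Cl`
Why: Silylation of a primary alcohol; the ether withstands the organometallic steps and the cyclocarbonylation.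

Step 2
Reactants: 2 tert-butyl[(4-chlorobut-2-yn-1-yl)oxy]dimethylsilane; 3 (4-bromobut-1-yn-1-yl)trimethylsilane
Product: 5 tert-butyldimethyl{[2-ethenylidene-6-(trimethylsilyl)hex-5-yn-1-yl]oxy}silane, via Grignard reagent 4 (not isolated)
Conditions: 3, Mg, THF, rt; then 2, CuBr·SMe2 (10 mol %), THF, −40 to 0 °C
Reagents that add atoms: none
Why: Copper-catalysed anti-SN2′ substitution of a propargylic chloride by a Grignard reagent, with γ-attack at the carbon bearing CH2OTBS, gives the 1,1-disubstituted allene; no stereocentre arises.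

Step 3
Reactants: 5 tert-butyldimethyl{[2-ethenylidene-6-(trimethylsilyl)hex-5-yn-1-yl]oxy}silane
Product: 6 tert-butyl[(2-ethenylidenehex-5-yn-1-yl)oxy]dimethylsilane
Conditions: K2CO3, MeOH, rt
Reagents that add atoms: none
Why: Methanolysis of the alkynyl C–Si bond; the alkyl silyl ether and the allene are inert to carbonate in methanol.

Step 4
Reactants: 6 tert-butyl[(2-ethenylidenehex-5-yn-1-yl)oxy]dimethylsilane
Product: 8 methyl 6-{[(tert-butyldimethylsilyl)oxy]methyl}octa-6,7-dien-2-ynoate, via lithium acetylide 7 (not isolated)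
Conditions: n-BuLi, THF, −78 °C; then ClCO2Me, −78 to 0 °C
Reagents that add atoms: methyl chloroformate, `COC(=O)Cl`
Why: Selective deprotonation of the terminal alkyne (far more acidic than the allenic CH2) and C-acylation of the acetylide give the ynoate.

Step 5
Reactants: 8 methyl 6-{[(tert-butyldimethylsilyl)oxy]methyl}octa-6,7-dien-2-ynoate
Product: 10 methyl (2Z)-6-{[(tert-butyldimethylsilyl)oxy]methyl}-2-[(4,4,5,5-tetramethyl-1,3,2-dioxaborolan-2-yl)methyl]octa-2,6,7-trienoate, via vinylalane 9 (not isolated)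
Conditions: i-Bu2AlH, HMPA, THF, 0 °C; then ICH2Bpin, 0 °C to rt
Reagents that add atoms: 2-(iodomethyl)-4,4,5,5-tetramethyl-1,3,2-dioxaborolane, `ICB1OC(C)(C)C(C)(C)O1`
Why: Conjugate syn-hydroalumination of the ynoate puts aluminium cis to the new vinylic hydrogen (the future H-7), and C-alkylation of the vinylalane by the iodomethylboronate gives the (2Z)-allylboronate with the C8 chain trans to CH2B, the geometry that leads to the trans lactone.

Step 6
Reactants: 11 hexa-1,5-diyne; 12 N,N-dimethylformamide (two equivalents)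
Product: 15 octa-2,6-diynedial, via dilithium diynediide 13 (not isolated), via bis(hemiaminal alkoxide) 14 (not isolated)
Conditions: n-BuLi (2.1 equiv), THF, −78 °C; DMF (3 equiv), −78 °C to rt; inverse quench into aq KH2PO4/MTBE, 0 °C; used at once
Reagents that add atoms: N,N-dimethylformamide (the second of the two equivalents of 12), `CN(C)C=O`
Why: Double formylation of a dilithium bis(acetylide): each acetylide terminus adds to one molecule of DMF, so two formyl groups (two carbons and two oxygens) are built in, the hemiaminal alkoxides persist until work-up, and the buffered inverse quench releases the sensitive bis-ynal without amine-induced decomposition.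

Step 7
Reactants: 15 octa-2,6-diynedial; 10 allylboronate (2.4 equiv)
Product: 17 1,6-bis[(2S,3S)-3-(3-{[(tert-butyldimethylsilyl)oxy]methyl}penta-3,4-dien-1-yl)-4-methylidene-5-oxooxolan-2-yl]hexa-1,5-diyne (C2-symmetric bis(allenyne) bis-lactone; 6S,7S,6′S,7′S), via bis(boryl ether) 16 (not isolated)
Conditions: (S)-3,3′-bis(2,4,6-triisopropylphenyl)-1,1′-binaphthyl-2,2′-diyl hydrogen phosphate (10 mol %), 4 Å MS, PhMe, −30 °C to rt; then PPTS, 40 °C
Reagents that add atoms: none
Why: Chiral phosphoric acid-catalysed allylboration through a closed chair with the alkynyl group equatorial: the C8 chain trans to CH2B gives the anti adduct (trans lactone), the (S)-acid directs attack to the Si face of each formyl group (6S, hence 7S), the boryl ether lactonises onto the methyl ester, and the two-directional course enriches the C2-symmetric product over a separable meso isomer.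

Step 8
Reactants: 17 bis(allenyne) bis-lactone; 18 carbon monoxide (two equivalents)
Product: 19 C15–C15′-linked bis[14-(tert-butyldimethylsilyloxy)-3-oxoguaia-1(10),4,11(13)-trien-12,6α-olide] (6S,7S in both halves)
Conditions: [Rh(CO)2Cl]2 (10 mol %), CO (1 atm), PhMe (0.01 M), 110 °C, slow addition of 17
Reagents that add atoms: none
Why: [Rh(CO)2Cl]2, a source of monovalent rhodium, coordinates the C4≡C5 triple bond together with the terminal C1=C2 π-bond of the allene, and oxidative coupling joins C5 to C1 in a rhodacyclopentene; migratory insertion of CO (the future C3) and reductive elimination then make C2–C3 and C3–C4, and the released catalyst repeats the sequence at the second allenyne. The closest known reaction is the rhodium-catalysed allenic Pauson–Khand cyclocarbonylation of lactone-tethered allenynes to bicyclo[5.3.0]decadienones. Each cyclopentenone (C1–C5) closes by this [2+2+1] union of alkyne, alkene and CO, and each seven-membered ring (C1, C5–C10) closes in the same C1–C5 bond-forming event across the four-atom tether C6–C9, which leaves the internal C1=C10 bond inside the larger ring. No stereocentre is created; C6 and C7 are spectators, and the neutral conditions leave them and the α-methylene lactones untouched. The step needs the distal and not the proximal allene π-bond to react, which rhodium (unlike Mo(CO)6, which favours the proximal bond) and the four-atom tether secure, and it needs carbonylation to outrun β-hydride elimination from the allyl-rhodium form of the metallacycle, which CO saturation, high dilution and slow addition favour; the two reacting sites are insulated from each other by the C15–C15′ ethylene bridge.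

Step 9
Reactants: 19 bis(silyl ether) bis-dienone
Product: 20 C15–C15′-linked bis[14-hydroxy-3-oxoguaia-1(10),4,11(13)-trien-12,6α-olide]
Conditions: HF·pyridine, pyridine, THF, 0 °C to rt
Reagents that add atoms: none
Why: Buffered fluoride cleavage of the two primary silyl ethers; dienones and α-methylene lactones tolerate these conditions.

Step 10
Reactants: 20 bis(allylic alcohol)
Product: 21 14,14′-bis(methyl carbonate) of 20
Conditions: ClCO2Me, pyridine, CH2Cl2, 0 °C
Reagents that add atoms: methyl chloroformate, `COC(=O)Cl`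
Why: Acylation of the primary allylic alcohols installs the leaving groups for ionisation by palladium.

Step 11
Reactants: 21 bis(allylic carbonate)
Product: 22 C15–C15′-linked bis[3-oxo-1αH-guaia-4,10(14),11(13)-trien-12,6α-olide]
Conditions: Pd(OAc)2 (10 mol %), n-Bu3P (10 mol %), HCO2H, Et3N, THF, rt to 40 °C
Reagents that add atoms: none
Why: Palladium-catalysed formate hydrogenolysis of an allylic carbonate with allylic transposition: zerovalent palladium ionises the C14 carbonate, formate decarboxylates to a palladium hydride, and with the trialkylphosphine the hydride goes to the substituted terminus C1 from the metal-bearing face, expected to be the α-face away from the C7–C8 fold, giving 1α-H and the C10=C14 methylene in both halves.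

Step 12
Reactants: 22 bis(exomethylene) bis-enone
Product: 23 13,13′-bis(phenylsulfonyl)-11βH,11′βH-tetrahydro derivative of 22 (both lactone methylenes masked as sulfones)
Conditions: PhSO2Na, AcOH, DMF, rt
Reagents that add atoms: sodium benzenesulfinate, `[Na+].[O-]S(=O)c1ccccc1`
Why: Sulfa-Michael addition of benzenesulfinic acid to the two α-methylene lactones, the only unhindered acceptors; the sulfone is inert to hydride and oxidant and leaves with base, and C11 (11β-H expected by protonation on the open face) is erased in step 15.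

Step 13
Reactants: 23 bis(sulfone) bis-enone
Product: 24 C15–C15′-linked bis[3-(dimethylphenylsilyloxy)-13-(phenylsulfonyl)-1αH,5αH,11βH-guaia-3,10(14)-dien-12,6α-olide]
Conditions: [(Ph3P)CuH]6 (5 mol %), PhMe2SiH (3 equiv), PhMe, rt
Reagents that add atoms: dimethylphenylsilane, `C[SiH](C)c1ccccc1`
Why: Copper hydride-catalysed 1,4-hydrosilylation of enones: hydride adds to C5 and C5′ on the α-face, anti to the β-oriented C1–C10 bond, which sets the cis ring fusion, and σ-bond metathesis with the silane traps each C3–C4 enolate regiospecifically; isolated methylenes and sulfones do not react.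

Step 14
Reactants: 24 bis(silyl enol ether)
Product: 26 sulfone-masked hydroxy diketone (primed half: 3′-oxo, 4′α-OH, 15′ β, 5′α-H; unprimed half: 3-oxo, 4-H, 5α-H; both halves 1αH, 10(14)-ene, 13-phenylsulfonyl-11βH lactone), via silyloxy epoxide 25 (not isolated)
Conditions: DMDO (1.0 equiv), acetone/CH2Cl2, −78 °C; then 1 M HCl, THF, 0 °C
Reagents that add atoms: dimethyldioxirane, `CC1(C)OO1`
Why: Rubottom oxidation: the dioxirane epoxidises one electron-rich tetrasubstituted enol ether on the convex α-face (cis to H-1′ and H-5′), so 4′-OH is α, while 1,1-disubstituted alkenes do not react at −78 °C; acid then opens the silyloxy epoxide to the α-hydroxy ketone and hydrolyses the untouched enol ether to the C3 ketone (either C4 epimer serves), and with one equivalent of oxidant the mono-oxidised compound should be the main component, to be separated from unoxidised and doubly oxidised material.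

Step 15
Reactants: 26 sulfone-masked hydroxy diketone
Product: 28 ainsliadimer A, via hydroxy diketone 27 (not isolated)
Conditions: DBU, CH2Cl2, rt
Reagents that add atoms: none
Why: E1cB loss of benzenesulfinate restores both α-methylene lactones, and the base then equilibrates the C3 ketone to its C3–C4 enolate, which closes the linking cyclopentane by intramolecular aldol addition (5-exo-trig) to the C3′ ketone; the β-oriented C15–C15′ tether allows only the cis-fused bicyclo[3.3.0] array, so C4 bonds to C3′ through its α-face and 3′-OH is α, cis to 4′-OH, with the quaternary C4 making the product the thermodynamic sink.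

Compound list
1 | 4-chlorobut-2-yn-1-ol | `OCC#CCCl` | starting material
2 | tert-butyl[(4-chlorobut-2-yn-1-yl)oxy]dimethylsilane | `CC(C)(C)[Si](C)(C)OCC#CCCl` | intermediate
3 | (4-bromobut-1-yn-1-yl)trimethylsilane | `C[Si](C)(C)C#CCCBr` | starting material
4 | [4-(trimethylsilyl)but-3-yn-1-yl]magnesium bromide | `C[Si](C)(C)C#CCC[Mg]Br` | intermediate
5 | tert-butyldimethyl{[2-ethenylidene-6-(trimethylsilyl)hex-5-yn-1-yl]oxy}silane | `C=C=C(CO[Si](C)(C)C(C)(C)C)CCC#C[Si](C)(C)C` | intermediate
6 | tert-butyl[(2-ethenylidenehex-5-yn-1-yl)oxy]dimethylsilane | `C=C=C(CO[Si](C)(C)C(C)(C)C)CCC#C` | intermediate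
7 | lithium acetylide of 6 | `[Li]C#CCCC(CO[Si](C)(C)C(C)(C)C)=C=C` | intermediate
8 | methyl 6-{[(tert-butyldimethylsilyl)oxy]methyl}octa-6,7-dien-2-ynoate | `COC(=O)C#CCCC(CO[Si](C)(C)C(C)(C)C)=C=C` | intermediate
9 | methyl 2-(diisobutylalumanyl)-6-{[(tert-butyldimethylsilyl)oxy]methyl}octa-2,6,7-trienoate (Al cis to H-3) | `COC(=O)/C(=C\CCC(CO[Si](C)(C)C(C)(C)C)=C=C)[Al](CC(C)C)CC(C)C` | intermediate
10 | methyl (2Z)-6-{[(tert-butyldimethylsilyl)oxy]methyl}-2-[(4,4,5,5-tetramethyl-1,3,2-dioxaborolan-2-yl)methyl]octa-2,6,7-trienoate | `COC(=O)/C(=C\CCC(CO[Si](C)(C)C(C)(C)C)=C=C)CB1OC(C)(C)C(C)(C)O1` | intermediate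
11 | hexa-1,5-diyne | `C#CCCC#C` | starting material
12 | N,N-dimethylformamide | `CN(C)C=O` | starting material
13 | dilithium hexa-1,5-diyne-1,6-diide | `[Li]C#CCCC#C[Li]` | intermediate
14 | dilithium 1,8-bis(dimethylamino)octa-2,6-diyne-1,8-diolate | `[Li]OC(N(C)C)C#CCCC#CC(O[Li])N(C)C` | intermediate
15 | octa-2,6-diynedial | `O=CC#CCCC#CC=O` | intermediate
16 | bis(pinacolboryl ether) of the open-chain bis(homoallylic alcohol) dimethyl ester (6S,7S,6′S,7′S) | `C=C(C(=O)OC)[C@H](CCC(CO[Si](C)(C)C(C)(C)C)=C=C)[C@H](OB1OC(C)(C)C(C)(C)O1)C#CCCC#C[C@@H](OB1OC(C)(C)C(C)(C)O1)[C@@H](CCC(CO[Si](C)(C)C(C)(C)C)=C=C)C(=C)C(=O)OC` | intermediate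
17 | 1,6-bis[(2S,3S)-3-(3-{[(tert-butyldimethylsilyl)oxy]methyl}penta-3,4-dien-1-yl)-4-methylidene-5-oxooxolan-2-yl]hexa-1,5-diyne | `C=C1C(=O)O[C@H](C#CCCC#C[C@H]2OC(=O)C(=C)[C@@H]2CCC(CO[Si](C)(C)C(C)(C)C)=C=C)[C@H]1CCC(CO[Si](C)(C)C(C)(C)C)=C=C` | intermediate
18 | carbon monoxide | `[C-]#[O+]` | starting material
19 | C15–C15′-linked bis[14-(tert-butyldimethylsilyloxy)-3-oxoguaia-1(10),4,11(13)-trien-12,6α-olide] | `C=C1C(=O)O[C@@H]2C3=C(CCC4=C5[C@H]6OC(=O)C(=C)[C@@H]6CCC(CO[Si](C)(C)C(C)(C)C)=C5CC4=O)C(=O)CC3=C(CO[Si](C)(C)C(C)(C)C)CC[C@@H]12` | intermediate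
20 | C15–C15′-linked bis[14-hydroxy-3-oxoguaia-1(10),4,11(13)-trien-12,6α-olide] | `C=C1C(=O)O[C@@H]2C3=C(CCC4=C5[C@H]6OC(=O)C(=C)[C@@H]6CCC(CO)=C5CC4=O)C(=O)CC3=C(CO)CC[C@@H]12` | intermediate
21 | 14,14′-bis(methyl carbonate) of 20 | `C=C1C(=O)O[C@@H]2C3=C(CCC4=C5[C@H]6OC(=O)C(=C)[C@@H]6CCC(COC(=O)OC)=C5CC4=O)C(=O)CC3=C(COC(=O)OC)CC[C@@H]12` | intermediate
22 | C15–C15′-linked bis[3-oxo-1αH-guaia-4,10(14),11(13)-trien-12,6α-olide] | `C=C1C(=O)O[C@@H]2C3=C(CCC4=C5[C@H]6OC(=O)C(=C)[C@@H]6CCC(=C)[C@@H]5CC4=O)C(=O)C[C@H]3C(=C)CC[C@@H]12` | intermediate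
23 | C15–C15′-linked bis[3-oxo-13-(phenylsulfonyl)-1αH,11βH-guaia-4,10(14)-dien-12,6α-olide] | `c1ccccc1S(=O)(=O)C[C@@H]1C(=O)O[C@@H]2C3=C(CCC4=C5[C@H]6OC(=O)[C@@H](CS(=O)(=O)c7ccccc7)[C@@H]6CCC(=C)[C@@H]5CC4=O)C(=O)C[C@H]3C(=C)CC[C@@H]12` | intermediate
24 | C15–C15′-linked bis[3-(dimethylphenylsilyloxy)-13-(phenylsulfonyl)-1αH,5αH,11βH-guaia-3,10(14)-dien-12,6α-olide] | `c1ccccc1S(=O)(=O)C[C@@H]1C(=O)O[C@@H]2[C@@H]3[C@@H](CC(O[Si](C)(C)c4ccccc4)=C3CCC3=C(O[Si](C)(C)c4ccccc4)C[C@H]4C(=C)CC[C@H]5[C@H](CS(=O)(=O)c6ccccc6)C(=O)O[C@@H]5[C@H]43)C(=C)CC[C@@H]12` | intermediate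
25 | 3′α,4′α-epoxide of 24 (silyloxy epoxide on one half, enol ether kept on the other) | `c1ccccc1S(=O)(=O)C[C@@H]1C(=O)O[C@@H]2[C@@H]3[C@@H](C[C@@]4(O[Si](C)(C)c5ccccc5)O[C@@]34CCC3=C(O[Si](C)(C)c4ccccc4)C[C@H]4C(=C)CC[C@H]5[C@H](CS(=O)(=O)c6ccccc6)C(=O)O[C@@H]5[C@H]43)C(=C)CC[C@@H]12` | intermediate
26 | sulfone-masked hydroxy diketone: 4′α-hydroxy-3,3′-dioxo, 1αH,5αH in both halves, 4-H (drawn α; epimer equally usable), 13,13′-bis(phenylsulfonyl) | `c1ccccc1S(=O)(=O)C[C@@H]1C(=O)O[C@@H]2[C@@H]3[C@@H](CC(=O)[C@]3(O)CC[C@H]3C(=O)C[C@H]4C(=C)CC[C@H]5[C@H](CS(=O)(=O)c6ccccc6)C(=O)O[C@@H]5[C@H]43)C(=C)CC[C@@H]12` | intermediate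
27 | hydroxy diketone with both α-methylene lactones restored (seco-aldol form of the target) | `C=C1C(=O)O[C@@H]2[C@@H]3[C@@H](CC(=O)[C@]3(O)CC[C@H]3C(=O)C[C@H]4C(=C)CC[C@H]5C(=C)C(=O)O[C@@H]5[C@H]43)C(=C)CC[C@@H]12` | intermediate
28 | ainsliadimer A | `C=C1C(=O)O[C@@H]2[C@@H]3[C@@H](C[C@@]4(O)[C@]3(O)CC[C@]43C(=O)C[C@H]4C(=C)CC[C@H]5C(=C)C(=O)O[C@@H]5[C@H]43)C(=C)CC[C@@H]12` | target

Total step count: 15. Longest linear sequence: 14 steps (steps 1–5, then 7–15); step 6 is a one-step side branch.

Steps most likely to fail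

Step 8 (double allenic Pauson–Khand). The allyl-rhodium form of the metallacycle may undergo β-hydride elimination to cross-conjugated trienes. Alternatively, the two electron-poor lactone methylenes may bind the metal or oligomerise at 110 °C before the second half has cyclised. The fallback removes these alkenes before the cyclocarbonylation. Setting out from 17, benzenesulfinic acid (PhSO2Na, AcOH, DMF) is added to both lactone methylenes to give the bis(sulfone) bis(allenyne) F1. The same [Rh(CO)2Cl]2/CO cyclocarbonylation then gives the sulfone-masked bis-dienone F2. DBU in CH2Cl2 expels sulfinate and the route is rejoined at 19.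

Step 11 (reductive allylic transposition). The hydride may be delivered to the primary terminus C14, giving the fully conjugated 10-methyl dienone, or to the β-face of C1; palladium hydride may also reduce a lactone methylene. The fallback replaces metal-hydride delivery by a sigmatropic one whose regiochemistry is fixed. Setting out from diol 20, a Mitsunobu reaction with 2-nitrobenzenesulfonohydrazide (PPh3, DEAD, THF, −30 °C) gives the bis(N-allyl-N-arylsulfonylhydrazine) F3. On warming to rt this loses arenesulfinic acid to the bis(allylic diazene) F4, whose retro-ene loss of dinitrogen places hydrogen on C1 and the double bond at C10=C14. The route is rejoined at 22.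

Step 13 (double conjugate hydrosilylation). The copper hydride may be unable to reach the fully substituted C5, or may add from the β-face and give the trans ring fusion. The fallback delivers hydride by migratory insertion at rhodium after oxidative addition of the silane rather than by nucleophilic copper hydride. Setting out from 23, RhCl(PPh3)3 (5 mol %) and Et3SiH in benzene at 70 °C give the bis(triethylsilyl enol ether) F5, which is also more robust to handling. One equivalent of DMDO at −78 °C gives the triethylsilyloxy epoxide F6, and aqueous acid opens it and hydrolyses the second enol ether. The route is rejoined at 26.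

Further compounds
F1 | step 8 | 1,6-bis{(2S,3S)-3-(3-{[(tert-butyldimethylsilyl)oxy]methyl}penta-3,4-dien-1-yl)-5-oxo-4-[(phenylsulfonyl)methyl]oxolan-2-yl}hexa-1,5-diyne (11βH) | `c1ccccc1S(=O)(=O)C[C@@H]1C(=O)O[C@H](C#CCCC#C[C@H]2OC(=O)[C@@H](CS(=O)(=O)c3ccccc3)[C@@H]2CCC(CO[Si](C)(C)C(C)(C)C)=C=C)[C@H]1CCC(CO[Si](C)(C)C(C)(C)C)=C=C`
F2 | step 8 | C15–C15′-linked bis[14-(tert-butyldimethylsilyloxy)-3-oxo-13-(phenylsulfonyl)-11βH-guaia-1(10),4-dien-12,6α-olide] | `c1ccccc1S(=O)(=O)C[C@@H]1C(=O)O[C@@H]2C3=C(CCC4=C5[C@H]6OC(=O)[C@@H](CS(=O)(=O)c7ccccc7)[C@@H]6CCC(CO[Si](C)(C)C(C)(C)C)=C5CC4=O)C(=O)CC3=C(CO[Si](C)(C)C(C)(C)C)CC[C@@H]12`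
F3 | step 11 | 14,14′-bis[1-(2-nitrophenylsulfonyl)hydrazin-1-yl] analogue of 20 | `C=C1C(=O)O[C@@H]2C3=C(CCC4=C5[C@H]6OC(=O)C(=C)[C@@H]6CCC(CN(N)S(=O)(=O)c7ccccc7[N+](=O)[O-])=C5CC4=O)C(=O)CC3=C(CN(N)S(=O)(=O)c4ccccc4[N+](=O)[O-])CC[C@@H]12`
F4 | step 11 | 14,14′-bis(diazenyl) analogue of 20 (bis(allylic diazene)) | `C=C1C(=O)O[C@@H]2C3=C(CCC4=C5[C@H]6OC(=O)C(=C)[C@@H]6CCC(CN=N)=C5CC4=O)C(=O)CC3=C(CN=N)CC[C@@H]12`
F5 | step 13 | C15–C15′-linked bis[13-(phenylsulfonyl)-3-(triethylsilyloxy)-1αH,5αH,11βH-guaia-3,10(14)-dien-12,6α-olide] | `c1ccccc1S(=O)(=O)C[C@@H]1C(=O)O[C@@H]2[C@@H]3[C@@H](CC(O[Si](CC)(CC)CC)=C3CCC3=C(O[Si](CC)(CC)CC)C[C@H]4C(=C)CC[C@H]5[C@H](CS(=O)(=O)c6ccccc6)C(=O)O[C@@H]5[C@H]43)C(=C)CC[C@@H]12`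
F6 | step 13 | 3′α,4′α-epoxide of F5 (triethylsilyloxy epoxide on one half) | `c1ccccc1S(=O)(=O)C[C@@H]1C(=O)O[C@@H]2[C@@H]3[C@@H](C[C@@]4(O[Si](CC)(CC)CC)O[C@@]34CCC3=C(O[Si](CC)(CC)CC)C[C@H]4C(=C)CC[C@H]5[C@H](CS(=O)(=O)c6ccccc6)C(=O)O[C@@H]5[C@H]43)C(=C)CC[C@@H]12`
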